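**Assumption:** the target SMILES has no stereocentre, so the compound is achiral and no stereocontrol is needed.

**Retrosynthetic overview**
- Target ⇐ one neutral hydrogenation that saturates an alkyne and removes four benzyl ethers; acid is avoided because the tertiary alcohol would close onto 5‑/7‑OH as a chroman.
- Side chain ⇐ Sonogashira coupling of 2‑methylbut‑3‑yn‑2‑ol with a 6‑iodoflavonol; the iodide ⇐ iodination ortho to a free, chelated 5‑OH (C‑6 selective).
- Flavonol ⇐ flavone by C‑3 hydroxylation (epoxidation and epoxide opening), then benzyl adjustment to free only 5‑OH.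
- Flavone ⇐ 2'‑hydroxychalcone by oxidative cyclisation; the pyranone C ring is the only ring formed, rings A and B are bought.
- Chalcone ⇐ Claisen–Schmidt aldol condensation of a phloroacetophenone dibenzyl ether with 4‑benzyloxybenzaldehyde (forms the future C2–C3 bond).

**Route**

Step 1
Reactants: 1 2,4,6-trihydroxyacetophenone
Product: 3 1-[2,4-bis(benzyloxy)-6-hydroxyphenyl]ethanone, via 1-[4-(benzyloxy)-2,6-dihydroxyphenyl]ethanone 2 (not isolated)
Conditions: BnBr (2.1 equiv), K2CO3 (2.5 equiv), DMF, rt to 40 °C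
Reagents that add atoms: benzyl bromide BrCc1ccccc1
Why: Williamson etherification alkylates the free 4‑OH first and then one ortho OH, and stops there because the last OH is locked in a hydrogen bond to the ketone carbonyl.

Step 2
Reactants: 3 1-[2,4-bis(benzyloxy)-6-hydroxyphenyl]ethanone; 4 4-(benzyloxy)benzaldehyde
Product: 6 (E)-1-[2,4-bis(benzyloxy)-6-hydroxyphenyl]-3-[4-(benzyloxy)phenyl]prop-2-en-1-one (the chalcone), via racemic β-hydroxy ketone aldol adduct 5 (not isolated)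
Conditions: KOH (50% aq., excess), EtOH/THF, rt, 24–48 h
Reagents that add atoms: none
Why: Claisen–Schmidt crossed aldol condensation gives one cross-product because only the ketone can enolise and the aldehyde cannot, and E1cB dehydration gives the conjugated E-enone, so no stereocentre remains.

Step 3
Reactants: 6 the chalcone
Product: 8 5,7-bis(benzyloxy)-2-[4-(benzyloxy)phenyl]-4H-chromen-4-one, via racemic 5,7,4'-tri-O-benzylflavanone 7 (not isolated)
Conditions: I2 (10 mol%), DMSO, 130 °C, 2–3 h; Na2S2O3 work-up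
Reagents that add atoms: none
Why: Iodine-catalysed oxidative cyclisation: oxa-Michael closure of the 2'‑OH gives the flavanone, which is α‑iodinated and loses HI to the aromatic γ‑pyrone while DMSO re-oxidises HI to I2.

Step 4
Reactants: 8 5,7-bis(benzyloxy)-2-[4-(benzyloxy)phenyl]-4H-chromen-4-one
Product: 10 5,7-bis(benzyloxy)-2-[4-(benzyloxy)phenyl]-3-hydroxy-4H-chromen-4-one, via racemic flavone 2,3-epoxide 9 (not isolated)
Conditions: DMDO (3–4 equiv, acetone solution), CH2Cl2, 0 °C to rt; then p-TsOH (cat.), CH2Cl2, rt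
Reagents that add atoms: dimethyldioxirane CC1(C)OO1
Why: Electrophilic epoxidation of the enol-ether-like C2=C3 bond by the neutral dioxirane, then acid-catalysed epoxide opening and tautomerisation, gives the 3‑hydroxyflavone, and this sequence avoids the aurone formation that the Algar–Flynn–Oyamada reaction suffers with 6'-alkoxychalcones.

Step 5
Reactants: 10 5,7-bis(benzyloxy)-2-[4-(benzyloxy)phenyl]-3-hydroxy-4H-chromen-4-one
Product: 11 3,5,7-tris(benzyloxy)-2-[4-(benzyloxy)phenyl]-4H-chromen-4-one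
Conditions: BnBr (1.3 equiv), K2CO3, DMF, rt to 50 °C
Reagents that add atoms: benzyl bromide BrCc1ccccc1
Why: Williamson etherification of the acidic enolic 3‑OH masks it before the A ring is iodinated and coupled.

Step 6
Reactants: 11 3,5,7-tris(benzyloxy)-2-[4-(benzyloxy)phenyl]-4H-chromen-4-one
Product: 12 3,7-bis(benzyloxy)-2-[4-(benzyloxy)phenyl]-5-hydroxy-4H-chromen-4-one
Conditions: MgBr2·OEt2 (3 equiv), toluene/Et2O, 80 °C; aq. NH4Cl
Reagents that add atoms: none
Why: Chelation-controlled debenzylation: Mg(II) bridges C4=O and the peri 5‑oxygen in a six-membered chelate, so bromide removes that benzyl group by SN2 while the 7‑ and 4'‑ethers cannot chelate and the 3‑ether forms only a weaker five-membered chelate.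

Step 7
Reactants: 12 3,7-bis(benzyloxy)-2-[4-(benzyloxy)phenyl]-5-hydroxy-4H-chromen-4-one
Product: 13 3,7-bis(benzyloxy)-2-[4-(benzyloxy)phenyl]-5-hydroxy-6-iodo-4H-chromen-4-one
Conditions: BnMe3N·ICl2 (1.1 equiv), CaCO3, CH2Cl2/MeOH (5:2), rt
Reagents that add atoms: benzyltrimethylammonium dichloroiodate C[N+](C)(C)Cc1ccccc1.Cl[I-]Cl
Why: Electrophilic aromatic iodination under buffered conditions goes ortho to the free chelated 5‑OH (C‑6) when 7‑O is alkylated, and the ether-only B ring and benzyl rings are too unreactive for this mild reagent.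

Step 8
Reactants: 13 3,7-bis(benzyloxy)-2-[4-(benzyloxy)phenyl]-5-hydroxy-6-iodo-4H-chromen-4-one
Product: 14 3,5,7-tris(benzyloxy)-2-[4-(benzyloxy)phenyl]-6-iodo-4H-chromen-4-one
Conditions: BnBr (2 equiv), K2CO3 (3 equiv), Bu4NI (cat.), DMF, 70 °C
Reagents that add atoms: benzyl bromide BrCc1ccccc1
Why: Williamson etherification under forcing conditions breaks the chelate and caps 5‑OH, so the phenol cannot cyclise onto the alkyne to a furan in the coupling step.

Step 9
Reactants: 14 3,5,7-tris(benzyloxy)-2-[4-(benzyloxy)phenyl]-6-iodo-4H-chromen-4-one; 15 2-methylbut-3-yn-2-ol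
Product: 16 3,5,7-tris(benzyloxy)-2-[4-(benzyloxy)phenyl]-6-(3-hydroxy-3-methylbut-1-yn-1-yl)-4H-chromen-4-one
Conditions: PdCl2(PPh3)2 (5 mol%), CuI (10 mol%), Et3N/DMF, 70 °C, Ar
Reagents that add atoms: none
Why: Sonogashira coupling of the aryl iodide with the terminal alkyne proceeds despite two ortho alkoxy groups, and the tertiary propargylic alcohol needs no protection.

Step 10
Reactants: 16 3,5,7-tris(benzyloxy)-2-[4-(benzyloxy)phenyl]-6-(3-hydroxy-3-methylbut-1-yn-1-yl)-4H-chromen-4-one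
Product: 18 3,5,7-trihydroxy-6-(3-hydroxy-3-methylbutyl)-2-(4-hydroxyphenyl)-4H-chromen-4-one (target), via saturated tetra-O-benzyl ether 17 (not isolated)
Conditions: H2 (1 atm), 10% Pd/C, THF/MeOH, rt
Reagents that add atoms: none
Why: Heterogeneous catalytic hydrogenation saturates the alkyne quickly and then hydrogenolyses all four O‑benzyl groups under neutral conditions, leaving the non-benzylic tertiary alcohol and the flavonol C2=C3 bond intact.

**Compound list**
1 | 2,4,6-trihydroxyacetophenone | CC(=O)c1c(O)cc(O)cc1O | starting material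
2 | 1-[4-(benzyloxy)-2,6-dihydroxyphenyl]ethanone | CC(=O)c1c(O)cc(OCc2ccccc2)cc1O | intermediate (not isolated)
3 | 1-[2,4-bis(benzyloxy)-6-hydroxyphenyl]ethanone | CC(=O)c1c(O)cc(OCc2ccccc2)cc1OCc1ccccc1 | intermediate
4 | 4-(benzyloxy)benzaldehyde | O=Cc1ccc(OCc2ccccc2)cc1 | starting material
5 | 1-[2,4-bis(benzyloxy)-6-hydroxyphenyl]-3-[4-(benzyloxy)phenyl]-3-hydroxypropan-1-one (racemic aldol adduct) | O=C(CC(O)c1ccc(OCc2ccccc2)cc1)c1c(O)cc(OCc2ccccc2)cc1OCc1ccccc1 | intermediate (not isolated)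
6 | (E)-1-[2,4-bis(benzyloxy)-6-hydroxyphenyl]-3-[4-(benzyloxy)phenyl]prop-2-en-1-one (chalcone) | O=C(/C=C/c1ccc(OCc2ccccc2)cc1)c1c(O)cc(OCc2ccccc2)cc1OCc1ccccc1 | intermediate
7 | 5,7-bis(benzyloxy)-2-[4-(benzyloxy)phenyl]chroman-4-one (racemic flavanone) | O=C1CC(c2ccc(OCc3ccccc3)cc2)Oc2cc(OCc3ccccc3)cc(OCc3ccccc3)c21 | intermediate (not isolated)
8 | 5,7-bis(benzyloxy)-2-[4-(benzyloxy)phenyl]-4H-chromen-4-one | O=c1cc(-c2ccc(OCc3ccccc3)cc2)oc2cc(OCc3ccccc3)cc(OCc3ccccc3)c12 | intermediate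
9 | 2,3-epoxide of 8 (racemic, cis-fused oxirane across C2–C3) | O=C1C2OC2(c2ccc(OCc3ccccc3)cc2)Oc2cc(OCc3ccccc3)cc(OCc3ccccc3)c21 | intermediate (not isolated)
10 | 5,7-bis(benzyloxy)-2-[4-(benzyloxy)phenyl]-3-hydroxy-4H-chromen-4-one | O=c1c(O)c(-c2ccc(OCc3ccccc3)cc2)oc2cc(OCc3ccccc3)cc(OCc3ccccc3)c12 | intermediate
11 | 3,5,7-tris(benzyloxy)-2-[4-(benzyloxy)phenyl]-4H-chromen-4-one | O=c1c(OCc2ccccc2)c(-c2ccc(OCc3ccccc3)cc2)oc2cc(OCc3ccccc3)cc(OCc3ccccc3)c12 | intermediate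
12 | 3,7-bis(benzyloxy)-2-[4-(benzyloxy)phenyl]-5-hydroxy-4H-chromen-4-one | O=c1c(OCc2ccccc2)c(-c2ccc(OCc3ccccc3)cc2)oc2cc(OCc3ccccc3)cc(O)c12 | intermediate
13 | 3,7-bis(benzyloxy)-2-[4-(benzyloxy)phenyl]-5-hydroxy-6-iodo-4H-chromen-4-one | O=c1c(OCc2ccccc2)c(-c2ccc(OCc3ccccc3)cc2)oc2cc(OCc3ccccc3)c(I)c(O)c12 | intermediate
14 | 3,5,7-tris(benzyloxy)-2-[4-(benzyloxy)phenyl]-6-iodo-4H-chromen-4-one | O=c1c(OCc2ccccc2)c(-c2ccc(OCc3ccccc3)cc2)oc2cc(OCc3ccccc3)c(I)c(OCc3ccccc3)c12 | intermediate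
15 | 2-methylbut-3-yn-2-ol | C#CC(C)(C)O | starting material
16 | 3,5,7-tris(benzyloxy)-2-[4-(benzyloxy)phenyl]-6-(3-hydroxy-3-methylbut-1-yn-1-yl)-4H-chromen-4-one | CC(C)(O)C#Cc1c(OCc2ccccc2)cc2oc(-c3ccc(OCc4ccccc4)cc3)c(OCc3ccccc3)c(=O)c2c1OCc1ccccc1 | intermediate
17 | 3,5,7-tris(benzyloxy)-2-[4-(benzyloxy)phenyl]-6-(3-hydroxy-3-methylbutyl)-4H-chromen-4-one | CC(C)(O)CCc1c(OCc2ccccc2)cc2oc(-c3ccc(OCc4ccccc4)cc3)c(OCc3ccccc3)c(=O)c2c1OCc1ccccc1 | intermediate (not isolated)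
18 | 3,5,7-trihydroxy-6-(3-hydroxy-3-methylbutyl)-2-(4-hydroxyphenyl)-4H-chromen-4-one (achiral) | CC(C)(O)CCc1c(O)cc2oc(-c3ccc(O)cc3)c(O)c(=O)c2c1O | target

**Totals**
Total step count: 10. Longest linear sequence: 10 steps (1 → 18); 4 and 15 are bought fragments.

**Three steps most likely to fail**

Step 4 (DMDO may attack benzylic C–H of the four benzyl ethers or stall on this electron-poor alkene). The fallback sets out from 8 and comes back at 10, and it replaces oxidation of the double bond by deprotonation at C‑3. LDA in THF at −78 °C gives the 3‑lithioflavone F1, which is trapped with B(OMe)3 to the dimethyl flavon‑3‑ylboronate F2. H2O2/AcOH then oxidises the C–B bond to give 10.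

Step 6 (MgBr2 may also cleave the 3‑O‑benzyl enol ether). The fallback sets out from 11 and comes back at 12, and it gives up selective cleavage. Complete hydrogenolysis of 11 (H2, Pd/C, THF/MeOH) gives kaempferol F3. Re-benzylation with 3.1 equiv BnBr and K2CO3 in DMF alkylates 7‑, 4'‑ and 3‑OH and spares the chelated 5‑OH, giving 12.

Step 7 (iodination could also occur at C‑8 or go twice). The fallback sets out from 12 and comes back at 18, and it delivers carbon to C‑6 by a sigmatropic shift that goes to the only free position ortho to O‑5.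
- Allyl bromide and K2CO3 in DMF at 60 °C give the 5‑O‑allyl ether F4.
- Aromatic Claisen rearrangement (PhNEt2, 190 °C) gives the 6‑allyl‑5‑hydroxy flavonol F5.
- Cross-metathesis with 2‑methylbut‑2‑ene (Grubbs II, CH2Cl2, 40 °C) gives the 6‑prenyl compound F6.
- Mukaiyama hydration (Co(acac)2, PhSiH3, O2, THF) gives the tertiary alcohol F7.
- Hydrogenolysis (H2, Pd/C) gives 18.

**Further compounds**
F1 | step 4 | 5,7-bis(benzyloxy)-2-[4-(benzyloxy)phenyl]-3-lithio-4H-chromen-4-one | [Li]c1c(-c2ccc(OCc3ccccc3)cc2)oc2cc(OCc3ccccc3)cc(OCc3ccccc3)c2c1=O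
F2 | step 4 | dimethyl {5,7-bis(benzyloxy)-2-[4-(benzyloxy)phenyl]-4-oxo-4H-chromen-3-yl}boronate | COB(OC)c1c(-c2ccc(OCc3ccccc3)cc2)oc2cc(OCc3ccccc3)cc(OCc3ccccc3)c2c1=O
F3 | step 6 | kaempferol (3,5,7-trihydroxy-2-(4-hydroxyphenyl)-4H-chromen-4-one) | O=c1c(O)c(-c2ccc(O)cc2)oc2cc(O)cc(O)c12
F4 | step 7 | 5-(allyloxy)-3,7-bis(benzyloxy)-2-[4-(benzyloxy)phenyl]-4H-chromen-4-one | C=CCOc1cc(OCc2ccccc2)cc2oc(-c3ccc(OCc4ccccc4)cc3)c(OCc3ccccc3)c(=O)c12
F5 | step 7 | 6-allyl-3,7-bis(benzyloxy)-2-[4-(benzyloxy)phenyl]-5-hydroxy-4H-chromen-4-one | C=CCc1c(OCc2ccccc2)cc2oc(-c3ccc(OCc4ccccc4)cc3)c(OCc3ccccc3)c(=O)c2c1O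
F6 | step 7 | 3,7-bis(benzyloxy)-2-[4-(benzyloxy)phenyl]-5-hydroxy-6-(3-methylbut-2-en-1-yl)-4H-chromen-4-one | CC(C)=CCc1c(OCc2ccccc2)cc2oc(-c3ccc(OCc4ccccc4)cc3)c(OCc3ccccc3)c(=O)c2c1O
F7 | step 7 | 3,7-bis(benzyloxy)-2-[4-(benzyloxy)phenyl]-5-hydroxy-6-(3-hydroxy-3-methylbutyl)-4H-chromen-4-one | CC(C)(O)CCc1c(OCc2ccccc2)cc2oc(-c3ccc(OCc4ccccc4)cc3)c(OCc3ccccc3)c(=O)c2c1O
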